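**Retrosynthetic overview**
1. Target 12 ⇐ 11 by one global hydrogenolysis (four benzyl ethers and the benzyl ester).
2. 11 ⇐ 10 by face-selective osmium dihydroxylation of an exocyclic alkene (C3–O and CH2–O bonds, sets C3); 10 ⇐ tetralone 9 by carbonyl methylenation.
3. 9 ⇐ acyclic alkylidene β-ketoester 7 by a one-flask catalytic asymmetric epoxidation (C–O bonds, sets C2) and epoxy-arene Friedel–Crafts closure (C1–C8a bond, C1 relayed from C2).
4. 7 ⇐ β-ketoester 5 + aldehyde 6 (Knoevenagel); 5 ⇐ acid 1 + Meldrum's acid 2 + benzyl alcohol 3.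
5. Ring order: both benzene rings are bought; ring B (the saturated ring of the tetralin) is the only ring made, in step 3.

The target is (1S,2S,3R): the aryl on C1 is cis to the C2–OH and trans to the carboxyl, and the C3–OH is trans to the C2–OH (the plicatic acid configuration, with a 3,4,5-trihydroxyphenyl ring).

Assumption: 1 and 6 are bought as catalogue compounds, and the ligand antipode used in step 3 is the one that gives the (2S)-epoxide (both antipodes are accessible from L- or D-pipecolic acid).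

**Route**

Step 1
Reactants: 1 2-[4-(benzyloxy)-3-methoxyphenyl]acetic acid; 2 Meldrum's acid; 3 benzyl alcohol
Product: 5 benzyl 4-[4-(benzyloxy)-3-methoxyphenyl]-3-oxobutanoate, via acyl Meldrum's acid 4 (not isolated)
Conditions: DCC, DMAP, CH2Cl2, 0 °C → rt; filter; then 3, toluene, 110 °C
Reagents that add atoms: none
Why: C-acylation of Meldrum's acid by the carbodiimide-activated acid, then thermal alcoholysis through the acyl ketene with loss of acetone and CO2, is the standard Meldrum's acid β-ketoester synthesis; no stereocenter is involved.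

Step 2
Reactants: 5 benzyl 4-[4-(benzyloxy)-3-methoxyphenyl]-3-oxobutanoate; 6 3,4,5-tris(benzyloxy)benzaldehyde
Product: 7 benzyl (2Z)-2-{[4-(benzyloxy)-3-methoxyphenyl]acetyl}-3-[3,4,5-tris(benzyloxy)phenyl]prop-2-enoate (Z major, some E)
Conditions: piperidine (10 mol %), AcOH (10 mol %), toluene, reflux, Dean–Stark
Reagents that add atoms: none
Why: Knoevenagel condensation at the doubly activated methylene of the β-ketoester; the E/Z ratio does not matter because both isomers converge in step 3.

Step 3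
Reactants: 7 benzyl (2Z)-2-{[4-(benzyloxy)-3-methoxyphenyl]acetyl}-3-[3,4,5-tris(benzyloxy)phenyl]prop-2-enoate
Product: 9 benzyl (1S,2S)-7-(benzyloxy)-2-hydroxy-6-methoxy-3-oxo-1-[3,4,5-tris(benzyloxy)phenyl]-1,2,3,4-tetrahydronaphthalene-2-carboxylate, via epoxy ketoester 8 (not isolated)
Conditions: Sc(OTf)3 (5 mol %), chiral N,N'-dioxide ligand (6 mol %; C2-symmetric, from pipecolic acid, N-(2,6-diisopropylphenyl) amide arms, propane-1,3-diyl linker), 30% aq H2O2 (1.2 equiv), THF, 0 °C; then Me2S, MgSO4; then Sc(OTf)3 (20 mol %), HFIP, 0 °C → rt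
Reagents that add atoms: hydrogen peroxide, OO
Why: Proposed new method: one trivalent scandium centre is used twice – ligated by the chiral N,N'-dioxide it chelates the 1,3-dicarbonyl of 7 so that H2O2 adds to the β-carbon on one face and the scandium peroxy-enolate (common to E- and Z-7) closes by C–O bond formation to the (2S)-epoxide 8, then unligated Sc(OTf)3 in HFIP ionises the p-benzyloxy-benzylic C–O bond and the tethered arene (position para to OMe) closes ring B on the face that leaves the aryl trans to the C2 ester, so C1 (S) is relayed from the oxygen-bearing C2 (S); the closest known reaction types are the chiral scandium N,N'-dioxide/H2O2 Weitz–Scheffer epoxidation of enones and arylidene 1,3-diketones, the stoichiometric chiral-hydroperoxide epoxidation of α-acyl cinnamates and the Lewis-acid epoxy-arene Friedel–Crafts cyclisation, none of which has been run as a catalytic asymmetric tandem on an unsymmetrical alkylidene β-ketoester.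

Step 4
Reactants: 9 benzyl (1S,2S)-7-(benzyloxy)-2-hydroxy-6-methoxy-3-oxo-1-[3,4,5-tris(benzyloxy)phenyl]-1,2,3,4-tetrahydronaphthalene-2-carboxylate
Product: 10 benzyl (1S,2S)-7-(benzyloxy)-2-hydroxy-6-methoxy-3-methylidene-1-[3,4,5-tris(benzyloxy)phenyl]-1,2,3,4-tetrahydronaphthalene-2-carboxylate
Conditions: Zn dust, CH2Br2, TiCl4, THF (reagent pre-formed at 0 °C); then 9, CH2Cl2, 0 °C → rt; NaHCO3 work-up
Reagents that add atoms: dibromomethane, BrCBr
Why: Takai–Lombardo methylenation uses a non-basic zinc/titanium methylene reagent that olefinates hindered, enolisable ketones without touching esters or the free tertiary alcohol, so the base-sensitive α-hydroxy-β-ketoester and both stereocenters are left intact.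

Step 5
Reactants: 10 benzyl (1S,2S)-7-(benzyloxy)-2-hydroxy-6-methoxy-3-methylidene-1-[3,4,5-tris(benzyloxy)phenyl]-1,2,3,4-tetrahydronaphthalene-2-carboxylate
Product: 11 benzyl (1S,2S,3R)-7-(benzyloxy)-2,3-dihydroxy-3-(hydroxymethyl)-6-methoxy-1-[3,4,5-tris(benzyloxy)phenyl]-1,2,3,4-tetrahydronaphthalene-2-carboxylate
Conditions: OsO4 (5 mol %), NMO, acetone/H2O 4:1, rt
Reagents that add atoms: osmium tetroxide (catalytic oxygen carrier), O=[Os](=O)(=O)=O; N-methylmorpholine N-oxide, C[N+]1([O-])CCOCC1; water, O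
Why: Upjohn dihydroxylation; the pseudoaxial C1 aryl shields the face of the exocyclic alkene cis to it (1,3-diaxial) and OsO4 also prefers to add anti to an allylic hydroxyl, so the new C3–O bond forms trans to the aryl and to the C2–OH, leaving the hydroxymethyl cis to them, which is 3R.

Step 6
Reactants: 11 benzyl (1S,2S,3R)-7-(benzyloxy)-2,3-dihydroxy-3-(hydroxymethyl)-6-methoxy-1-[3,4,5-tris(benzyloxy)phenyl]-1,2,3,4-tetrahydronaphthalene-2-carboxylate
Product: 12 (1S,2S,3R)-2,3,7-trihydroxy-3-(hydroxymethyl)-6-methoxy-1-(3,4,5-trihydroxyphenyl)-1,2,3,4-tetrahydronaphthalene-2-carboxylic acid (CNP0174537.1)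
Conditions: H2 (1 atm), 10% Pd/C, THF/MeOH, rt; filter under argon, lyophilise
Reagents that add atoms: none
Why: Catalytic hydrogenolysis cleaves the four aryl benzyl ethers and the benzyl ester in one operation under neutral conditions; the target has no benzylic C–O bond and no reducible group, so the three stereocenters are untouched.

**Compound list**
1 | 2-[4-(benzyloxy)-3-methoxyphenyl]acetic acid | COc1cc(CC(=O)O)ccc1OCc1ccccc1 | starting material
2 | Meldrum's acid (2,2-dimethyl-1,3-dioxane-4,6-dione) | CC1(C)OC(=O)CC(=O)O1 | starting material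
3 | benzyl alcohol | OCc1ccccc1 | starting material
4 | 5-{2-[4-(benzyloxy)-3-methoxyphenyl]-1-hydroxyethylidene}-2,2-dimethyl-1,3-dioxane-4,6-dione (acyl Meldrum's acid, enol form) | COc1cc(CC(O)=C2C(=O)OC(C)(C)OC2=O)ccc1OCc1ccccc1 | intermediate
5 | benzyl 4-[4-(benzyloxy)-3-methoxyphenyl]-3-oxobutanoate | COc1cc(CC(=O)CC(=O)OCc2ccccc2)ccc1OCc1ccccc1 | intermediate
6 | 3,4,5-tris(benzyloxy)benzaldehyde | O=Cc1cc(OCc2ccccc2)c(OCc2ccccc2)c(OCc2ccccc2)c1 | starting material
7 | benzyl (2Z)-2-{[4-(benzyloxy)-3-methoxyphenyl]acetyl}-3-[3,4,5-tris(benzyloxy)phenyl]prop-2-enoate (Z major) | COc1cc(CC(=O)/C(=C/c2cc(OCc3ccccc3)c(OCc3ccccc3)c(OCc3ccccc3)c2)C(=O)OCc2ccccc2)ccc1OCc1ccccc1 | intermediate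
8 | benzyl (2S,3R)-2-{[4-(benzyloxy)-3-methoxyphenyl]acetyl}-3-[3,4,5-tris(benzyloxy)phenyl]oxirane-2-carboxylate (aryl cis to the ester) | O=C(Cc1ccc(OCc2ccccc2)c(OC)c1)[C@@]1(C(=O)OCc2ccccc2)O[C@@H]1c1cc(OCc2ccccc2)c(OCc2ccccc2)c(OCc2ccccc2)c1 | intermediate
9 | benzyl (1S,2S)-7-(benzyloxy)-2-hydroxy-6-methoxy-3-oxo-1-[3,4,5-tris(benzyloxy)phenyl]-1,2,3,4-tetrahydronaphthalene-2-carboxylate | COc1cc2c(cc1OCc1ccccc1)[C@H](c1cc(OCc3ccccc3)c(OCc3ccccc3)c(OCc3ccccc3)c1)[C@@](O)(C(=O)OCc1ccccc1)C(=O)C2 | intermediate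
10 | benzyl (1S,2S)-7-(benzyloxy)-2-hydroxy-6-methoxy-3-methylidene-1-[3,4,5-tris(benzyloxy)phenyl]-1,2,3,4-tetrahydronaphthalene-2-carboxylate | COc1cc2c(cc1OCc1ccccc1)[C@H](c1cc(OCc3ccccc3)c(OCc3ccccc3)c(OCc3ccccc3)c1)[C@@](O)(C(=O)OCc1ccccc1)C(=C)C2 | intermediate
11 | benzyl (1S,2S,3R)-7-(benzyloxy)-2,3-dihydroxy-3-(hydroxymethyl)-6-methoxy-1-[3,4,5-tris(benzyloxy)phenyl]-1,2,3,4-tetrahydronaphthalene-2-carboxylate | COc1cc2c(cc1OCc1ccccc1)[C@H](c1cc(OCc3ccccc3)c(OCc3ccccc3)c(OCc3ccccc3)c1)[C@@](O)(C(=O)OCc1ccccc1)[C@](O)(CO)C2 | intermediate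
12 | (1S,2S,3R)-2,3,7-trihydroxy-3-(hydroxymethyl)-6-methoxy-1-(3,4,5-trihydroxyphenyl)-1,2,3,4-tetrahydronaphthalene-2-carboxylic acid | COc1cc2c(cc1O)[C@H](c1cc(O)c(O)c(O)c1)[C@@](O)(C(=O)O)[C@](O)(CO)C2 | target

**Totals**
Total step count: 6. Longest linear sequence: 6 steps (1 → 12).

**Steps most likely to fail**

Step 3 (the proposed new step). The risks are:
- the level and sense of induction (an opposite sense is met with the ligand antipode);
- a direct Lewis-acid Friedel–Crafts conjugate addition of the arene to 7 before epoxidation, which would give the tetralone without the C2 oxygen;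
- an acyl shift of the ionised epoxide competing with ring closure;
- whether ring closure really gives the aryl trans to the ester: 8 is drawn with the aryl cis to the ester, so an invertive (SN2-like) opening would give the C1 epimer, and the outcome rests on the ionising conditions.

Fallback, known chemistry, setting out from 7 and coming back at 9: 7 is epoxidised with a stoichiometric TADDOL-derived hydroperoxide (TADOOH, the antipode giving the 2S epoxide) and a lithium base (LiOH or n-BuLi) in THF at low temperature. This is the established reagent-controlled epoxidation of α-acyl cinnamates. Epoxide 8 is isolated and purified, then cyclised in a separate flask with a Lewis acid (BF3·OEt2 or SnCl4, CH2Cl2, −78 → 0 °C) to 9. This detour makes no compound beyond 8 (F0).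

Step 4. The ketone is flanked by a fully substituted carbinol carbon and a benzylic CH2, so it is hindered and easily enolised. The exocyclic alkene can also migrate into conjugation with ring A under Lewis acid.

Fallback, setting out from 9 and coming back at 10 (Peterson olefination in place of the titanium reagent): Me3SiCH2MgCl with anhydrous CeCl3 (THF, −78 °C, excess to cover the free hydroxyl) adds to the ketone. The product is the β-hydroxysilane benzyl (1S,2S)-7-(benzyloxy)-2,3-dihydroxy-6-methoxy-3-[(trimethylsilyl)methyl]-1-[3,4,5-tris(benzyloxy)phenyl]-1,2,3,4-tetrahydronaphthalene-2-carboxylate F1, as either C3 epimer since both eliminate to the same alkene. KH in THF at 0 °C then removes trimethylsilanol to give 10.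

Step 5. The alkene is 1,1-disubstituted next to a quaternary centre, so osmylation may be slow. The ester on C2 flanks the desired face, so the facial ratio is not guaranteed.

Fallback, setting out from 9 and coming back at 11 (a temporary silicon tether delivers the hydroxymethyl carbon cis to the C2 oxygen, so the face is fixed by connectivity and 10 is bypassed):
- The C2–OH of 9 is silylated with (bromomethyl)chlorodimethylsilane and imidazole in DMF to give benzyl (1S,2S)-7-(benzyloxy)-2-{[(bromomethyl)dimethylsilyl]oxy}-6-methoxy-3-oxo-1-[3,4,5-tris(benzyloxy)phenyl]-1,2,3,4-tetrahydronaphthalene-2-carboxylate F2.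
- SmI2 in THF at −78 °C effects an intramolecular Barbier addition to the C3 ketone. This gives the cis-fused siloxane benzyl (1S,2S,3S)-7-(benzyloxy)-3-hydroxy-6-methoxy-2,3-[oxy(dimethylsilanediyl)methylene]-1-[3,4,5-tris(benzyloxy)phenyl]-1,2,3,4-tetrahydronaphthalene-2-carboxylate F3 (O on C2, CH2 on C3, C3–OH trans to the C2 oxygen).
- Tamao–Fleming oxidation (KF, KHCO3, 30% H2O2, THF/MeOH, rt) converts the C–Si bond into the primary alcohol and frees the C2–OH, giving 11.

**Further compounds**
F0 | step 3 | none | none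
F1 | step 4 | benzyl (1S,2S)-7-(benzyloxy)-2,3-dihydroxy-6-methoxy-3-[(trimethylsilyl)methyl]-1-[3,4,5-tris(benzyloxy)phenyl]-1,2,3,4-tetrahydronaphthalene-2-carboxylate (C3 epimers) | COc1cc2c(cc1OCc1ccccc1)[C@H](c1cc(OCc3ccccc3)c(OCc3ccccc3)c(OCc3ccccc3)c1)[C@@](O)(C(=O)OCc1ccccc1)C(O)(C[Si](C)(C)C)C2
F2 | step 5 | benzyl (1S,2S)-7-(benzyloxy)-2-{[(bromomethyl)dimethylsilyl]oxy}-6-methoxy-3-oxo-1-[3,4,5-tris(benzyloxy)phenyl]-1,2,3,4-tetrahydronaphthalene-2-carboxylate | COc1cc2c(cc1OCc1ccccc1)[C@H](c1cc(OCc3ccccc3)c(OCc3ccccc3)c(OCc3ccccc3)c1)[C@@](O[Si](C)(C)CBr)(C(=O)OCc1ccccc1)C(=O)C2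
F3 | step 5 | benzyl (1S,2S,3S)-7-(benzyloxy)-3-hydroxy-6-methoxy-2,3-[oxy(dimethylsilanediyl)methylene]-1-[3,4,5-tris(benzyloxy)phenyl]-1,2,3,4-tetrahydronaphthalene-2-carboxylate (cis-fused oxasilolane) | COc1cc2c(cc1OCc1ccccc1)[C@H](c1cc(OCc3ccccc3)c(OCc3ccccc3)c(OCc3ccccc3)c1)[C@@](O[Si](C)(C)C4)(C(=O)OCc1ccccc1)[C@@]4(O)C2
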